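**Plan**

- Numbering used: ring A = C1–C5 and C10 (C3 ketone, C4 gem-dimethyl); ring B = C5–C10; C11 = OCH2 on C9; C12 = methyl on C8; C15 = methyl on C10.
- Enabling feature: ring B is a cyclohexene whose single alkene C7=C8 sits opposite the C5–C10 bond and whose stereocentres C5, C10 and C9 are contiguous. This is the footprint of a diene C6=C7–C8=C9 added across an alkene C5=C10.
- Cuts: C1–C2 (ring A, after reinstating a C1=C2 enone), then C5–C6 and C9–C10 together (ring B). This leaves a dienyl umbelliferyl ether (cut at aryl O–C11) and an (E)-2-methyl-2-enal carrying the methyl ketone (cut at C5=C10).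
- Forward: the two fragments (2 and 3 steps) are joined by an enantioselective Diels–Alder reaction that makes ring B. An aldol condensation then closes ring A, and conjugate reduction of the enone completes the target.
- Stereochemistry: C5/C10 trans from the (E)-enal, C9 from the endo approach to the (E)-diene, absolute configuration from the chiral oxazaborolidinium catalyst. No centre is epimerisable afterwards.

Key step: step 6

Assumption: the (3aS) catalyst is assigned Re-face delivery at C10 from the formyl C–H···O binding model for 2-substituted enals; should the adduct prove antipodal, the (3aR) catalyst would be used with nothing else changed.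

**Route**

Step 1
Reactants: 1 (2E)-3-methylpent-2-en-4-yn-1-ol
Product: 2 (2E)-3-methylpenta-2,4-dien-1-ol
Conditions: H2 (1 atm), Pd/CaCO3 poisoned with Pb(OAc)2, quinoline, EtOAc, 0 °C to rt, stopped after 1 equiv H2
Reagents that add atoms: none
Why: Semihydrogenation of a terminal alkyne over lead-poisoned palladium with quinoline should stop at the vinyl group, so the conjugated enyne becomes the diene while the trisubstituted (E)-alkene is carried over unchanged; no stereocentre is formed.

Step 2
Reactants: 2 (2E)-3-methylpenta-2,4-dien-1-ol; 3 umbelliferone (7-hydroxy-2H-chromen-2-one)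
Product: 4 7-{[(2E)-3-methylpenta-2,4-dien-1-yl]oxy}-2H-chromen-2-one
Conditions: PPh3, DIAD (added last, dropwise), THF, 0 °C to rt
Reagents that add atoms: none
Why: Mitsunobu etherification, in which the acidic phenol protonates the PPh3–DIAD betaine and then displaces the primary allylic alkoxyphosphonium directly at C11, so the (E)-diene geometry is kept, while slow addition of DIAD to premixed PPh3 keeps free azo compound away from the diene.

Step 3
Reactants: 5 methyl 2,2-dimethyl-3-oxobutanoate
Product: 6 2,2-dimethylbutane-1,3-diol (racemic)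
Conditions: LiAlH4, THF, 0 °C to rt; aq. NaOH work-up
Reagents that add atoms: none
Why: Hydride reduction with LiAlH4 of the non-enolisable β-keto ester should reduce ester and ketone alike to the 1,3-diol; the carbinol centre forms as a racemate and is erased in step 4.

Step 4
Reactants: 6 2,2-dimethylbutane-1,3-diol
Product: 7 2,2-dimethyl-3-oxobutanal
Conditions: (COCl)2, DMSO, CH2Cl2, −78 °C; Et3N, −78 °C to 0 °C; used crude (volatile)
Reagents that add atoms: none
Why: Swern oxidation converts the primary and the secondary alcohol in one operation, and the quaternary carbon between the two carbonyl groups excludes enolisation, chlorination or elimination there.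

Step 5
Reactants: 7 2,2-dimethyl-3-oxobutanal; 8 2-(triphenylphosphoranylidene)propanal
Product: 9 (2E)-2,4,4-trimethyl-5-oxohex-2-enal
Conditions: toluene, 90 °C
Reagents that add atoms: none
Why: Wittig olefination with a formyl-stabilised ylide should engage only the aldehyde (the hindered methyl ketone is inert to stabilised ylides) and give the (E)-2-methyl-2-enal, with CHO trans to the tertiary alkyl group.

Step 6
Reactants: 4 7-{[(2E)-3-methylpenta-2,4-dien-1-yl]oxy}-2H-chromen-2-one; 9 (2E)-2,4,4-trimethyl-5-oxohex-2-enal
Product: 10 (1S,2R,6R)-1,3-dimethyl-6-(2-methyl-3-oxobutan-2-yl)-2-{[(2-oxo-2H-chromen-7-yl)oxy]methyl}cyclohex-3-ene-1-carbaldehyde (5R,9R,10S in the numbering of the plan)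
Conditions: (3aS)-1-(2-methylphenyl)-3,3-diphenyltetrahydro-1H,3H-pyrrolo[1,2-c][1,3,2]oxazaborole (24 mol%) + HNTf2 (20 mol%), CH2Cl2, −25 °C; 9 (2 equiv), then 4, about 1 M, −20 °C to 4 °C; Et3N quench
Reagents that add atoms: none
Why: The oxazaborolidinium cation binds the formyl oxygen of s-trans 9 (with a formyl C–H···O contact to the ring oxygen) and lowers its LUMO, so that the s-cis diene 4 adds in a concerted, asynchronous [4π+2π] cycloaddition in which C5–C6 forms ahead of C9–C10. The closest known reaction type is the cationic oxazaborolidine-catalysed Diels–Alder addition of (E)-2-methyl-2-enals to acyclic 1-substituted dienes, applied here to an unusually bulky β-substituent. Ring B closes as the six-membered cycloaddition ring, both new bonds being ring bonds made suprafacially on diene and dienophile. C5 and C10 inherit the (E)-geometry of the enal (C1 trans to C4, the later trans ring fusion); C9 is fixed against C10 by the endo position of the formyl group, which ends cis to the outward CH2OAr of the (E)-diene so that C11 is trans to the C10 methyl (the exo mode would force the tertiary alkyl group under the diene); the absolute sense comes from the catalyst, whose phenyl group cis to the bound aldehyde covers the Si face of C10 and leaves the Re face to the diene. The step needs C6 rather than C9 to bond to C5, which is secured by the size of the CMe2C(O)CH3 group (it can approach only the unsubstituted diene terminus) and by the larger HOMO coefficient that the C9 substituent places on C6. Because the coumarin carbonyl competes reversibly for boron and the dienophile is hindered, the enal is used in excess at high concentration with a raised catalyst loading, and slightly less HNTf2 than oxazaborolidine keeps free acid away from the allylic aryl ether.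

Step 7
Reactants: 10 (1S,2R,6R)-1,3-dimethyl-6-(2-methyl-3-oxobutan-2-yl)-2-{[(2-oxo-2H-chromen-7-yl)oxy]methyl}cyclohex-3-ene-1-carbaldehyde
Product: 12 enone 7-{[(1R,4aR,8aS)-2,5,5,8a-tetramethyl-6-oxo-1,4,4a,5,6,8a-hexahydronaphthalen-1-yl]methoxy}-2H-chromen-2-one, via ring A aldol 11 (not isolated)
Conditions: pyrrolidine (0.3 equiv), AcOH (0.3 equiv), toluene, 80 °C
Reagents that add atoms: none
Why: Intramolecular aldol condensation under amine-salt catalysis, in which the C1 aldehyde has no α-hydrogen and the C3 ketone can enolise only toward the methyl group C2 (C4 is quaternary), so a single 6-(enolendo)-exo-trig closure is possible and dehydration to the conjugated C1=C2 enone drives it forward; no stereocentre is retained from the aldol and none is epimerisable (C5 and C9 are not α to a carbonyl, C10 is quaternary).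

Step 8
Reactants: 12 enone 7-{[(1R,4aR,8aS)-2,5,5,8a-tetramethyl-6-oxo-1,4,4a,5,6,8a-hexahydronaphthalen-1-yl]methoxy}-2H-chromen-2-one
Product: 14 target 7-{[(1R,4aR,8aS)-2,5,5,8a-tetramethyl-6-oxo-1,4,4a,5,6,7,8,8a-octahydronaphthalen-1-yl]methoxy}-2H-chromen-2-one, via silyl enol ether 13 (not isolated)
Conditions: [(Ph3P)CuH]6 (5 mol%), PhMe2SiH (1.3 equiv), toluene, rt; then 1 M HCl, THF, rt
Reagents that add atoms: none
Why: Copper hydride conjugate reduction (catalytic [(Ph3P)CuH]6 turned over by the silane) should deliver hydride to C1 of the ketone-conjugated alkene and give the silyl enol ether, hydrolysed on acidic work-up; the enone reacts much faster than the electron-rich coumarin lactone alkene, the isolated C7=C8 bond is inert, and no stereocentre is created.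

**Compound list**

1 | (2E)-3-methylpent-2-en-4-yn-1-ol | C#C/C(C)=C/CO | starting material
2 | (2E)-3-methylpenta-2,4-dien-1-ol | C=C/C(C)=C/CO | intermediate
3 | umbelliferone (7-hydroxy-2H-chromen-2-one) | Oc1ccc2ccc(=O)oc2c1 | starting material
4 | 7-{[(2E)-3-methylpenta-2,4-dien-1-yl]oxy}-2H-chromen-2-one | C=C/C(C)=C/COc1ccc2ccc(=O)oc2c1 | intermediate
5 | methyl 2,2-dimethyl-3-oxobutanoate | COC(=O)C(C)(C)C(C)=O | starting material
6 | 2,2-dimethylbutane-1,3-diol (racemic) | CC(O)C(C)(C)CO | intermediate
7 | 2,2-dimethyl-3-oxobutanal | CC(=O)C(C)(C)C=O | intermediate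
8 | 2-(triphenylphosphoranylidene)propanal | CC(C=O)=P(c1ccccc1)(c1ccccc1)c1ccccc1 | starting material
9 | (2E)-2,4,4-trimethyl-5-oxohex-2-enal | O=C/C(C)=C/C(C)(C)C(C)=O | intermediate
10 | (1S,2R,6R)-1,3-dimethyl-6-(2-methyl-3-oxobutan-2-yl)-2-{[(2-oxo-2H-chromen-7-yl)oxy]methyl}cyclohex-3-ene-1-carbaldehyde | CC1=CC[C@@H](C(C)(C)C(C)=O)[C@](C)(C=O)[C@@H]1COc1ccc2ccc(=O)oc2c1 | intermediate
11 | 7-{[(1R,4aR,8aS)-8-hydroxy-2,5,5,8a-tetramethyl-6-oxo-1,4,4a,5,6,7,8,8a-octahydronaphthalen-1-yl]methoxy}-2H-chromen-2-one (ring A aldol, either carbinol epimer, not isolated) | CC1=CC[C@H]2C(C)(C)C(=O)CC(O)[C@]2(C)[C@@H]1COc1ccc2ccc(=O)oc2c1 | intermediate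
12 | 7-{[(1R,4aR,8aS)-2,5,5,8a-tetramethyl-6-oxo-1,4,4a,5,6,8a-hexahydronaphthalen-1-yl]methoxy}-2H-chromen-2-one | CC1=CC[C@H]2C(C)(C)C(=O)C=C[C@]2(C)[C@@H]1COc1ccc2ccc(=O)oc2c1 | intermediate
13 | 7-{[(1R,4aR,8aS)-6-{[dimethyl(phenyl)silyl]oxy}-2,5,5,8a-tetramethyl-1,4,4a,5,8,8a-hexahydronaphthalen-1-yl]methoxy}-2H-chromen-2-one (silyl enol ether, not isolated) | CC1=CC[C@H]2C(C)(C)C(O[Si](C)(C)c3ccccc3)=CC[C@]2(C)[C@@H]1COc1ccc2ccc(=O)oc2c1 | intermediate
14 | 7-{[(1R,4aR,8aS)-2,5,5,8a-tetramethyl-6-oxo-1,4,4a,5,6,7,8,8a-octahydronaphthalen-1-yl]methoxy}-2H-chromen-2-one | CC1=CC[C@H]2C(C)(C)C(=O)CC[C@]2(C)[C@@H]1COc1ccc2ccc(=O)oc2c1 | target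

**Count**

Total steps: 8. Longest linear sequence: 6 steps (steps 3–8, from 5 through 6, 7, 9, 10 and 12 to 14).

**Steps most likely to fail**

1. Step 6 (cycloaddition). The addition may stall because the tertiary alkyl group shields C5 while the coumarin carbonyl ties up the boron cation. The acid may also ionise the allylic aryl ether, so that the diene is lost to oligomerisation before it reacts. Fallback, setting out from 2 and returning at 14: the C11 oxygen is carried as a silyl ether and the coumarin is attached last. Dienol 2 would be silylated (i-Pr3SiCl, imidazole, DMF) to the triisopropylsilyl dienyl ether F1. F1 and enal 9 would be combined under the catalyst system of step 6 to give the silyl cycloadduct F2; with no Lewis-basic lactone and no ionisable aryl ether present, the AlBr3-activated form of the same oxazaborolidine or high pressure could be applied if needed. Pyrrolidine/AcOH would then close ring A through the silyl aldol F3 to the silyl enone F4. Copper hydride reduction as in step 8 would give, through the bis-silyl enol ether F5, the silyl-protected ketone F6 with no unsaturated lactone in competition. Bu4NF in THF would free the keto alcohol F7, and a Mitsunobu reaction of F7 with umbelliferone 3 (PPh3, DIAD, THF) would deliver 14.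

2. Step 8 (conjugate reduction). Chemoselectivity may be lost if hydride transfer to the coumarin C3=C4 bond competes with reduction of the ring A enone, giving over-reduction. Fallback, setting out from 12 and returning at 14: the copper hydride is replaced by palladium-catalysed hydrostannation, which adds to enones but leaves unsaturated esters and lactones alone. Treatment of 12 with Bu3SnH and catalytic Pd(PPh3)4 in THF containing AcOH at rt should form the tributylstannyl enol ether F8, which is protonated in the flask by the acetic acid to give 14.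

3. Step 5 (olefination). Olefination of the neopentyl-type aldehyde may be sluggish, allowing a second olefination of the product enal or nucleophile-induced deformylation of the β-keto aldehyde to compete. Fallback, setting out from 7 and returning at 9: the aldehyde is olefinated with a more nucleophilic phosphonate anion and the oxidation level is corrected afterwards. A Horner–Wadsworth–Emmons reaction of 7 with triethyl 2-phosphonopropionate (LiCl, DBU, MeCN) should give the (E)-keto enoate F9. Excess i-Bu2AlH (CH2Cl2, −78 °C) would reduce ester and ketone to the (E)-ene-1,5-diol F10, and Swern oxidation of both alcohols returns 9.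

**Further compounds**

F1 | step 6 | triisopropyl{[(2E)-3-methylpenta-2,4-dien-1-yl]oxy}silane | C=C/C(C)=C/CO[Si](C(C)C)(C(C)C)C(C)C
F2 | step 6 | (1S,2R,6R)-1,3-dimethyl-6-(2-methyl-3-oxobutan-2-yl)-2-{[(triisopropylsilyl)oxy]methyl}cyclohex-3-ene-1-carbaldehyde | CC1=CC[C@@H](C(C)(C)C(C)=O)[C@](C)(C=O)[C@@H]1CO[Si](C(C)C)(C(C)C)C(C)C
F3 | step 6 | (4aS,5R,8aR)-4-hydroxy-1,1,4a,6-tetramethyl-5-{[(triisopropylsilyl)oxy]methyl}-3,4,4a,5,8,8a-hexahydronaphthalen-2(1H)-one (either carbinol epimer, not isolated) | CC1=CC[C@H]2C(C)(C)C(=O)CC(O)[C@]2(C)[C@@H]1CO[Si](C(C)C)(C(C)C)C(C)C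
F4 | step 6 | (4aS,5R,8aR)-1,1,4a,6-tetramethyl-5-{[(triisopropylsilyl)oxy]methyl}-4a,5,8,8a-tetrahydronaphthalen-2(1H)-one | CC1=CC[C@H]2C(C)(C)C(=O)C=C[C@]2(C)[C@@H]1CO[Si](C(C)C)(C(C)C)C(C)C
F5 | step 6 | dimethyl(phenyl){[(4aS,5R,8aR)-1,1,4a,6-tetramethyl-5-{[(triisopropylsilyl)oxy]methyl}-1,4,4a,5,8,8a-hexahydronaphthalen-2-yl]oxy}silane (not isolated) | CC1=CC[C@H]2C(C)(C)C(O[Si](C)(C)c3ccccc3)=CC[C@]2(C)[C@@H]1CO[Si](C(C)C)(C(C)C)C(C)C
F6 | step 6 | (4aS,5R,8aR)-1,1,4a,6-tetramethyl-5-{[(triisopropylsilyl)oxy]methyl}-3,4,4a,5,8,8a-hexahydronaphthalen-2(1H)-one | CC1=CC[C@H]2C(C)(C)C(=O)CC[C@]2(C)[C@@H]1CO[Si](C(C)C)(C(C)C)C(C)C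
F7 | step 6 | (4aS,5R,8aR)-5-(hydroxymethyl)-1,1,4a,6-tetramethyl-3,4,4a,5,8,8a-hexahydronaphthalen-2(1H)-one | CC1=CC[C@H]2C(C)(C)C(=O)CC[C@]2(C)[C@@H]1CO
F8 | step 8 | 7-{[(1R,4aR,8aS)-2,5,5,8a-tetramethyl-6-[(tributylstannyl)oxy]-1,4,4a,5,8,8a-hexahydronaphthalen-1-yl]methoxy}-2H-chromen-2-one (not isolated) | CC1=CC[C@H]2C(C)(C)C(O[Sn](CCCC)(CCCC)CCCC)=CC[C@]2(C)[C@@H]1COc1ccc2ccc(=O)oc2c1
F9 | step 5 | ethyl (2E)-2,4,4-trimethyl-5-oxohex-2-enoate | CCOC(=O)/C(C)=C/C(C)(C)C(C)=O
F10 | step 5 | (2E)-2,4,4-trimethylhex-2-ene-1,5-diol (racemic) | OC/C(C)=C/C(C)(C)C(C)O
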